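The numbers in the tables were computed on assumed constants, noise included.

Take the easy step first: before you plan on taking this flask off as finished, count how many half-lives of L fit into its time. L is charged, D is held, and G is read as L falls.

the same everywhere: D 3.3 mM (held)
- Monday's: L 0.040 M; run made earlier
- Thursday's: L 0.088 M; run made earlier
- flask: L 0.059 M; time 30 h

- Monday's (time / h: G / %, L / %): 4.00: 12, 72; 10.0: 24, 48; 20.0: 37, 26; 30.0: 44, 12
- Thursday's (time / h: G / %, L / %): 8.00: 19, 38; 15.0: 26, 22; 25.0: 31, 9; 30.0: 29, 8

(scatter of a reading: 2 percentage points)

- at 30 h, what has stopped the reaction, if anything has (forward and back rates have come level / it is still moving / all of L has reacted)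
- amount of G at 30 h, in percent of the L charged

- the earlier runs were read with a standard deviation of 2 percentage points
- at the start none of D is in solution
- a reading or a percentage of G counts all its forms, free or not
- the reaction counts as stopped when no species that holds the L changes by six tenths of a point or more over the second half of the time

Let k be the fraction of L lost per hour (a pseudo-first-order constant), read from the last Monday reading and from Thursday's at 25.0 h, as k = −ln(fraction left)/time:

k on Monday = 0.0707 /h
k on Thursday = 0.0963 /h

Thursday's charge is the bigger and its k the bigger, so take k as a straight line in the charge:

k in this flask = 0.0808 /h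
half-life T = ln(2)/k = 8.58 h
n = time/T = 3.50
L left = 8.85%

Call n the half-life count. By this count L is at 29.7% halfway through, a reckoned drop of 21 percentage points over the second half, far past the stopping mark. Do not plan on a finished flask at 30 h.

For G, my own reckoning takes G per L used, from the same two readings: 0.500 on Monday, 0.341 on Thursday, and on a straight line in the charge 0.437 in this flask. That gives G at 39.8%.

The forecast says it is still moving, with G at 38%, which is less than my figure, and argues that “L is still falling at nearly 1 point per hour”.

The flask gives it is still moving, with G at 35.7%.

    D ⇌ X, rate k1*(csat - [X]) (kL = 5.73 /h)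
    L + X → G (k = 13.8 /M/h)
    L + G → E (k = 0.835 /M/h)
    Z ⇌ G, rate k4*(cs4 - [G]) while solid is left; crystals form when [G] > cs4 (solubility = 47.0 mM, k = 5.25 /h)
    2 L → J (k = 0.504 /M/h)

It is still moving mainly because the time given is short: the count of 3.50 put L at 8.85%, and this flask holds 9.87%. A longer stay is what turns the forecast's verdict: in this flask left until 300 h, L stands at 0%, conversion of L rises from 90.1% to 100%, and G stands at 39.7%. Count the neighbour flask charged with 0.015 M of L for the same 30 h, running the line on below Monday's charge: k =  0.0573 /h, T = 12.1 h, n = 2.48, leaving 17.9% of L; that flask held 18%.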